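## Structural features

27 is a cyclohex-2-en-1-one (ring atoms C1–C6: C1 carbonyl, C2=C3 alkene) with a secondary allylic hydroxyl at C4 and a fully substituted carbinol at C6; C6 carries, through C1′, a seventeen-carbon chain (C1′–C17′) with a secondary carbinol at C2′ and a Z alkene at C10′=C11′. The three stereocentres, C4 (S), C6 (R) and C2′ (S), are never adjacent: C4 and C6 are 1,3 across the C5 methylene with their hydroxyls cis on the ring, and C6 and C2′ are 1,3 across C1′. Fragile elements are the 4-hydroxy enone (loss of water and aromatisation under acid or base), the C1/C6 α-ketol (acyloin shift), the C2′ hydroxyl that can close onto C1 as a five-membered hemiketal, and the isolated Z alkene, which excludes peracids, ozone, osmium reagents and hydrogenation once the chain is attached. The real difficulty is the quaternary C6 carbinol, whose configuration must be fixed relative to both C4 and C2′ although no neighbouring stereocentre shields one of its faces. The key step uses the 1,3-diol formed by C4–OH and C6–OH across C5: in an open-chain precursor an E-trisubstituted C5=C6 alkene next to the C4 carbinol, with the C1′ arm cis to C4, lets allylic 1,3-strain pass the C4 configuration to C6 in a hydroxyl-directed epoxidation, and hydride at C5 then turns the epoxy alcohol into the diol. C2′ lies outside this relay and is brought in with a resolved terminal epoxide; the ring is closed only afterwards, at C2=C3, by metathesis between vinyl groups on C1 and C4.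

## Logic of the disconnections

27 ⇒ 26 ⇒ 25. No skeletal bond is cut: the three hydroxyls are masked as silyl ethers and the C1 carbonyl is taken back to a carbinol. The reason is that the 4-hydroxy enone and the α-ketol should not meet bases, organometallics or the metathesis catalyst. The gain is that the sensitive functionality appears only in the last two steps. The demand is an oxidation that finds C1–OH as the only free hydroxyl, and a final desilylation that is neither basic nor strongly acidic.

25 ⇒ 24. The ring bond C2=C3 is cut (metathesis retron). Both alkene carbons become terminal vinyl groups, one on C1 and one on C4, so the ring becomes an open chain whose stereocentres can be set by acyclic methods. The demand is that the ruthenium carbene closes the six-membered ring faster than it touches C10′=C11′.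

24 ⇒ 23 ⇒ 22 ⇒ 21. C1–C2 is cut (vinyl nucleophile plus aldehyde), and C1 is then taken back through the primary alcohol to its PMB ether. C1 thereby becomes a protected hydroxymethyl group on C6, which is the third C6 substituent that the epoxidation substrate needs. The demand is orthogonality of PMB against TES and TBS, and a capped C6 oxygen so that neither an acetal nor a lactol forms at C1.

21 ⇒ 20 ⇒ 19. The silyl groups at C4–O and C6–O are removed and the C5–H bond is replaced by the C5–O bond of an oxirane (1,3-diol ⇒ 2,3-epoxy alcohol). The C6 carbinol becomes an epoxide carbon whose configuration is an alkene-face problem. The demand is hydride attack at C5 only, which the C4 alkoxide and the full substitution of C6 both favour.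

19 ⇒ 18. The C5–O and C6–O bonds are cut. Two stereocentres disappear and leave an E alkene plus the single carbinol C4. The demand is delivery of oxygen to one face of C5=C6 under control of C4, and to no other alkene.

18 ⇒ 17 ⇒ 16. Protecting groups only: C4–OH may be free at the epoxidation and not before, C2′–OH must be capped, so C4 carries a TES group that leaves in the presence of the C2′ TBS ether. The demand is selective methanolysis of the less hindered silyl ether.

16 ⇒ 14 + 4 (through 15). C6–C1′ is cut into an alkenyl nucleophile and a terminal epoxide. Two fragments of similar size result, C2′ arrives ready-made, and no stereocentre is created. The demand is retention of the alkene geometry and attack at the terminal epoxide carbon.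

14 ⇒ 13 ⇒ 11 (through 12). C6–I and C5–H are disconnected as an anti addition of hydride and iodine across an alkyne. The E geometry of the later alkene is reduced to the known trans-hydroalumination of a propargylic alcohol. The demand is that the C4 alkoxide, not the C1 ether, steers aluminium to C6.

11 ⇒ 10 ⇒ 6 + 7 (through 8 and 9); 6 ⇒ 5. C4–C5 is cut into an acetylide and an enal, and the C4 configuration is assigned to an enzymatic resolution of the ester. Three-carbon starting materials result. The demand is usable discrimination between a vinyl and an alkynyl substituent by the enzyme.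

4 ⇒ 3 ⇒ 2 ⇒ 1. C1′ is removed as a sulfur-ylide methylene and the C2′ configuration is assigned to a hydrolytic kinetic resolution. The chain, with its Z alkene already in place, comes from 1. The demand is an oxidation and an epoxidation that leave C10′=C11′ untouched.

## Other disconnections considered

Alternative 1: The cut is the ring bond C1–C2, with C1 held as the carbonyl of a γ-lactone whose ring oxygen is the C2′ oxygen (A2). In the forward step t-BuLi would exchange the iodine of the Z-iodoalkene of A2; the C2 alkenyllithium would add to C1, the tetrahedral intermediate would collapse, and A1 would result with the enone in place and C2′–OH set free.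
- In its favour: the closure delivers C1 at the ketone level and C2=C3 with the ring geometry, so no redox changes at C1 and no ruthenium carbene near C10′=C11′ are needed. The lactone ties C2′ and C6 into one five-membered ring, so C6 can be built by enolate chemistry on the face away from the C2′ chain.
- Against it here: C6 must be made quaternary on that lactone ring by two enolate reactions, one of them an alkylation with a β-branched, β-oxygenated electrophile carrying C4. The only control element is a substituent 1,3 across a nearly flat enolate, so selectivity at the quaternising step is uncertain. In the key step t-BuLi must exchange iodine faster than it adds to the lactone carbonyl.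
- Comparison: both plans bring in two stereocentres independently and derive C6 from a third element, this one from C2′ through a ring, the chosen one from C4 through acyclic allylic strain; neither relay is clearly the more secure. Mechanistically both depend on a Z-alkenyllithium with a cis silyloxy group that can accept a silyl shift, an equal hazard. In step economy after the key step alternative 1 is the better plan: one deprotection from A1, against eight operations from 19.

Alternative 2: No ring C–C bond is cut. The six ring carbons come from the phenyl group of A5, and the C–O bonds at C1, C6, C3 and C4 are disconnected in turn. Dissolving-metal reduction of A5 and cis-dihydroxylation of the trisubstituted ring alkene so formed would give A4. The key step, VO(acac)2 with t-BuOOH, would epoxidise the remaining C3=C4 ring alkene on the face of the two hydroxyls to give A3. Oxidation of C1–OH and β-elimination of the epoxide would then reveal the enone and C4–OH together.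
- In its favour: no ring closure, a very short sequence, and a directed epoxidation inside a six-membered ring with both hydroxyls on one face. That is a better-defined facial problem than the open-chain relay of the chosen plan, and on this point alternative 2 is the better.
- Against it here: the configuration of C6, and with it of C1, C3 and C4, must be created in the dihydroxylation of a flat cyclohexadiene whose faces differ only through the remote C2′ centre. It therefore rests on reagent control over a cyclic trisubstituted alkene, a class for which ligand-controlled dihydroxylation is less dependable. The osmium reagent must also choose that alkene over the second ring alkene and over C10′=C11′, and the dissolving-metal step must leave the chain alkene in place.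
- Comparison: structurally the alternative obtains the ring for nothing but leaves the decisive stereocentre to its least predictable step, whereas the chosen plan spends more steps so that each stereocentre comes from a resolved fragment or from a relay with a clear conformational model. Mechanistically the two key steps are the same reaction type, homoallylic and ring-constrained there, allylic and acyclic here. In step count alternative 2 is clearly the shorter.

Alternative 3: The cut is the ring bond C1–C6 between an aldehyde carbon and a ketone carbon (A7). Behind it, C5–C6 and C6–C1′ would be made by using C6 as a dithiane acyl-anion equivalent that opens 4 and a second terminal epoxide. In the key step a triazolium-derived carbene with Et3N would convert the C1 aldehyde into its Breslow intermediate, which would add to the C6 ketone and give A6. In ketone numbering A6 is a 2-alkyl-2-hydroxy-4-silyloxycyclohexanone; a 5-silyloxy locant would not fit, because the silyloxy carbon is C4 of the target.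
- In its favour: the assembly is three-component and more convergent than the chosen plan, which is a point on which it is the better. C4 and C2′ would both come from resolved epoxides, and C6 would form directly as the α-ketol under nearly neutral conditions. A later dehydrogenation could only go toward C2, because C6 is quaternary.
- Against it here: C6 is created in the ring closure with control only from C4 across the forming ring, or from a chiral carbene whose sense would have to match C4 and C2′. A7 is a ketone flanked by two β-silyloxy carbons and can lose silanol by E1cB under the amine base. Its enolisable positions open a competing aldol closure to a five-membered ring. A6 still lacks C2=C3, so a dehydrogenation would have to be run on the α-ketol at the end.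
- Comparison: structurally both plans take C4 and C2′ from resolved building blocks; the chosen plan sets C6 by a relay with a defined rotamer model, alternative 3 sets it in a cyclisation whose preference is harder to predict. Mechanistically alternative 3 avoids organolithium, hydride and metathesis steps on the full chain, which is an advantage for the Z alkene. In step count the two plans are about equal once the dehydrogenation and protecting-group steps are included.

Key step: step 12

Remarks. Ring locants C1–C6 and chain locants C1′–C17′ of 27 are used for every intermediate. The lipase is assumed to follow the usual size rule for secondary alcohols (vinyl as the medium group, the alkynyl arm as the large group), which makes the (R)-ester the fast-reacting enantiomer. The (S,S)-cobalt salen catalyst is assumed to spare the (S)-epoxide, as with simple terminal alkyl epoxides.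

## Route

Step 1
Reactants: 1 (9Z)-hexadec-9-en-1-ol
Product: 2 (9Z)-hexadec-9-enal
Conditions: TEMPO (10 mol%), PhI(OAc)2, CH2Cl2, rt
Reagents that add atoms: none
Why: Oxoammonium-mediated oxidation (TEMPO/PhI(OAc)2) stops at the aldehyde and does not touch the Z alkene.

Step 2
Reactants: 2 (9Z)-hexadec-9-enal
Product: 3 rac-2-[(8Z)-pentadec-8-en-1-yl]oxirane
Conditions: Me3S+ I−, n-BuLi, THF, −10 °C; then 2, −10 °C → rt
Reagents that add atoms: trimethylsulfonium iodide, C[S+](C)C.[I-]
Why: Corey–Chaykovsky epoxidation: the sulfur ylide adds to the aldehyde and the betaine closes with loss of Me2S, which adds C1′ and leaves the remote alkene alone; the product is racemic at C2′.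

Step 3
Reactants: 3 rac-2-[(8Z)-pentadec-8-en-1-yl]oxirane
Product: 4 (2S)-2-[(8Z)-pentadec-8-en-1-yl]oxirane
Conditions: (S,S)-(salen)Co(OAc) (0.5 mol%; trivalent cobalt, salen = N,N′-bis(3,5-di-tert-butylsalicylidene)cyclohexane-1,2-diamine dianion), H2O (0.55 equiv), THF, 0 °C → rt
Reagents that add atoms: none
Why: Hydrolytic kinetic resolution of a terminal epoxide: the catalyst should hydrolyse the (R)-epoxide much faster, so the (S)-epoxide remains and is separated from the diol; this sets C2′.

Step 4
Reactants: 5 prop-2-yn-1-ol
Product: 6 1-methoxy-4-[(prop-2-yn-1-yloxy)methyl]benzene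
Conditions: NaH, 4-MeOC6H4CH2Cl, n-Bu4NI (cat.), THF/DMF, 0 °C → rt
Reagents that add atoms: 4-methoxybenzyl chloride, COc1ccc(CCl)cc1
Why: Williamson ether synthesis on the alkoxide; the O–H is far more acidic than the alkyne C–H, so only oxygen is alkylated.

Step 5
Reactants: 6 1-methoxy-4-[(prop-2-yn-1-yloxy)methyl]benzene; 7 prop-2-enal
Product: 10 rac-6-[(4-methoxybenzyl)oxy]hex-1-en-4-yn-3-yl acetate, via lithium acetylide 8 (not isolated), via lithium alkoxide 9 (not isolated)
Conditions: n-BuLi, THF, −78 °C; 7, −78 °C; Ac2O, −78 → 0 °C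
Reagents that add atoms: acetic anhydride, CC(=O)OC(C)=O
Why: The hard lithium acetylide adds 1,2 to the enal (C4–C5 bond), and the alkoxide is acylated in the same flask, giving the racemic ester as substrate for the enzyme.

Step 6
Reactants: 10 rac-6-[(4-methoxybenzyl)oxy]hex-1-en-4-yn-3-yl acetate
Product: 11 (3R)-6-[(4-methoxybenzyl)oxy]hex-1-en-4-yn-3-ol
Conditions: Burkholderia cepacia lipase (immobilised), phosphate buffer pH 7/acetone, 30 °C, stopped below half conversion
Reagents that add atoms: none
Why: Enzymatic kinetic resolution by ester hydrolysis: with vinyl as the medium and the alkynyl arm as the large substituent the (R)-acetate should be cleaved faster, which sets C4; the (S)-acetate is removed by chromatography.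

Step 7
Reactants: 11 (3R)-6-[(4-methoxybenzyl)oxy]hex-1-en-4-yn-3-ol
Product: 13 (3R,4Z)-5-iodo-6-[(4-methoxybenzyl)oxy]hexa-1,4-dien-3-ol, via cyclic alkenylaluminate 12 (not isolated)
Conditions: NaAlH2(OCH2CH2OCH3)2, THF, −20 → 0 °C; then I2, THF, −78 → −20 °C
Reagents that add atoms: iodine, II
Why: Trans-hydroalumination of a propargylic alcohol: the C4 alkoxide holds aluminium, hydride goes to C5 and aluminium to C6 in a five-membered ring, and iodinolysis with retention gives the Z-iodoalkene that fixes the later E geometry. The mixture is kept at or below 0 °C so that the alanate does not expel the C1 alkoxide.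

Step 8
Reactants: 13 (3R,4Z)-5-iodo-6-[(4-methoxybenzyl)oxy]hexa-1,4-dien-3-ol
Product: 14 (3R,4Z)-5-iodo-6-[(4-methoxybenzyl)oxy]-3-[(triethylsilyl)oxy]hexa-1,4-diene
Conditions: Et3SiCl, imidazole, CH2Cl2, 0 °C
Reagents that add atoms: chlorotriethylsilane, CC[Si](Cl)(CC)CC
Why: Standard silylation; TES is chosen because it tolerates t-BuLi at −78 °C and can later be removed in the presence of a TBS ether.

Step 9
Reactants: 14 (3R,4Z)-5-iodo-6-[(4-methoxybenzyl)oxy]-3-[(triethylsilyl)oxy]hexa-1,4-diene; 4 (2S)-2-[(8Z)-pentadec-8-en-1-yl]oxirane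
Product: 16 (3R,4E,7S,15Z)-5-{[(4-methoxybenzyl)oxy]methyl}-3-[(triethylsilyl)oxy]docosa-1,4,15-trien-7-ol, via alkenyllithium 15 (not isolated)
Conditions: t-BuLi (2.0 equiv), Et2O, −78 °C; then 4, BF3·OEt2, −78 °C
Reagents that add atoms: none
Why: Iodine–lithium exchange proceeds with retention of alkene geometry, and the BF3-activated epoxide is opened by SN2 attack at its terminal carbon C1′ (C6–C1′ bond), so C2′ is untouched. Ether solvent and −78 °C suppress silyl migration and alkoxide loss from the alkenyllithium.

Step 10
Reactants: 16 (3R,4E,7S,15Z)-5-{[(4-methoxybenzyl)oxy]methyl}-3-[(triethylsilyl)oxy]docosa-1,4,15-trien-7-ol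
Product: 17 (3R,4E,7S,15Z)-7-[(tert-butyldimethylsilyl)oxy]-5-{[(4-methoxybenzyl)oxy]methyl}-3-[(triethylsilyl)oxy]docosa-1,4,15-triene
Conditions: t-BuMe2SiCl, imidazole, DMAP (cat.), DMF, rt
Reagents that add atoms: tert-butyldimethylsilyl chloride, CC(C)(C)[Si](C)(C)Cl
Why: Silylation of the secondary C2′ hydroxyl, so that it cannot bind the epoxidation catalyst later; the TES ether is stable under these buffered conditions.

Step 11
Reactants: 17 (3R,4E,7S,15Z)-7-[(tert-butyldimethylsilyl)oxy]-5-{[(4-methoxybenzyl)oxy]methyl}-3-[(triethylsilyl)oxy]docosa-1,4,15-triene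
Product: 18 (3R,4E,7S,15Z)-7-[(tert-butyldimethylsilyl)oxy]-5-{[(4-methoxybenzyl)oxy]methyl}docosa-1,4,15-trien-3-ol
Conditions: PPTS (cat.), MeOH/CH2Cl2, 0 °C
Reagents that add atoms: none
Why: Acid-catalysed methanolysis removes the less hindered TES ether much faster than the TBS ether; the weak acid and low temperature protect the bis-allylic carbinol from ionisation.

Step 12
Reactants: 18 (3R,4E,7S,15Z)-7-[(tert-butyldimethylsilyl)oxy]-5-{[(4-methoxybenzyl)oxy]methyl}docosa-1,4,15-trien-3-ol
Product: 19 (1R)-1-[(2S,3S)-3-{(2S,10Z)-2-[(tert-butyldimethylsilyl)oxy]heptadec-10-en-1-yl}-3-{[(4-methoxybenzyl)oxy]methyl}oxiran-2-yl]prop-2-en-1-ol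
Conditions: VO(acac)2 (5 mol%), t-BuOOH (anhydrous, in decane), CH2Cl2, 0 °C → rt
Reagents that add atoms: tert-butyl hydroperoxide, CC(C)(C)OO
Why: t-BuOOH oxidises VO(acac)2 to a pentavalent oxovanadium species that takes up the C4 alkoxide and the tert-butylperoxide as ligands, and the metal-bound peroxide oxygen is passed to C5=C6 within this complex in one concerted, stereospecific syn transfer (hydroxyl-directed vanadium epoxidation of a secondary allylic alcohol). The oxirane therefore closes by a single [2+1] oxygen-atom transfer in which both C–O bonds form together, so the E geometry of 18 fixes the relative configuration of C5 and C6. C6, and with it C5, is controlled by C4: the C1′ methylene is cis to C4, so any rotamer with the vinyl group or the oxygen in the alkene plane suffers allylic 1,3-strain, the C4–H bond eclipses C5=C6, and the vanadium-bound oxygen reaches the alkene only from the face on which the C4 oxygen then stands, which gives the threo epoxy alcohol. The facial selectivity needed is threo over erythro and comes from the cis C1′ arm; because vanadium prefers a smaller O–C4–C5=C6 angle than this rotamer offers, the preference should be useful but not complete, and the minor epoxy alcohol is to be removed by chromatography. The site selectivity needed is C5=C6 over the vinyl group, secured by the higher nucleophilicity of the trisubstituted alkene, and over C10′=C11′, secured because C1–O and C2′–O are capped as PMB and TBS ethers and C4–OH is the only ligand for vanadium. Oxidation of the bis-allylic carbinol to the dienone is held back by low temperature and anhydrous oxidant.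

Step 13
Reactants: 19 (1R)-1-[(2S,3S)-3-{(2S,10Z)-2-[(tert-butyldimethylsilyl)oxy]heptadec-10-en-1-yl}-3-{[(4-methoxybenzyl)oxy]methyl}oxiran-2-yl]prop-2-en-1-ol
Product: 20 (3S,5S,7S,15Z)-7-[(tert-butyldimethylsilyl)oxy]-5-{[(4-methoxybenzyl)oxy]methyl}docosa-1,15-diene-3,5-diol
Conditions: NaAlH2(OCH2CH2OCH3)2, THF, 0 °C → rt; aq. potassium sodium tartrate
Reagents that add atoms: none
Why: Hydroxyl-directed hydride opening of a 2,3-epoxy alcohol: the C4 alkoxyaluminate delivers hydride to C5 by SN2, C6 is fully substituted and cannot be attacked, and the epoxide oxygen stays on C6 with its configuration, giving the 1,3-diol with the C4/C6 relationship of the target.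

Step 14
Reactants: 20 (3S,5S,7S,15Z)-7-[(tert-butyldimethylsilyl)oxy]-5-{[(4-methoxybenzyl)oxy]methyl}docosa-1,15-diene-3,5-diol
Product: 21 (3S,5R,7S,15Z)-7-[(tert-butyldimethylsilyl)oxy]-5-{[(4-methoxybenzyl)oxy]methyl}-3,5-bis[(triethylsilyl)oxy]docosa-1,15-diene
Conditions: Et3SiOTf, 2,6-lutidine, CH2Cl2, −78 → 0 °C
Reagents that add atoms: triethylsilyl trifluoromethanesulfonate, CC[Si](CC)(CC)OS(=O)(=O)C(F)(F)F
Why: The silyl triflate is reactive enough to cap the tertiary C6 hydroxyl as well as the secondary C4 hydroxyl; capping both prevents acetal formation in the PMB cleavage and lactol formation at the aldehyde stage.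

Step 15
Reactants: 21 (3S,5R,7S,15Z)-7-[(tert-butyldimethylsilyl)oxy]-5-{[(4-methoxybenzyl)oxy]methyl}-3,5-bis[(triethylsilyl)oxy]docosa-1,15-diene
Product: 22 (2R,4S,12Z)-4-[(tert-butyldimethylsilyl)oxy]-2-[(triethylsilyl)oxy]-2-{(2S)-2-[(triethylsilyl)oxy]but-3-en-1-yl}nonadec-12-en-1-ol
Conditions: DDQ, CH2Cl2/pH 7 buffer (10:1), 0 °C
Reagents that add atoms: none
Why: Oxidative cleavage of the PMB ether through the benzylic oxocarbenium ion and its hydrolysis; the buffer keeps the TES ethers intact and no free hydroxyl is near enough to trap the cation.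

Step 16
Reactants: 22 (2R,4S,12Z)-4-[(tert-butyldimethylsilyl)oxy]-2-[(triethylsilyl)oxy]-2-{(2S)-2-[(triethylsilyl)oxy]but-3-en-1-yl}nonadec-12-en-1-ol
Product: 23 (2R,4S,12Z)-4-[(tert-butyldimethylsilyl)oxy]-2-[(triethylsilyl)oxy]-2-{(2S)-2-[(triethylsilyl)oxy]but-3-en-1-yl}nonadec-12-enal
Conditions: Dess–Martin periodinane, NaHCO3, CH2Cl2, 0 °C → rt
Reagents that add atoms: none
Why: Dess–Martin oxidation of the neopentyl-type primary alcohol; the aldehyde has no α-hydrogen and cannot enolise or epimerise.

Step 17
Reactants: 23 (2R,4S,12Z)-4-[(tert-butyldimethylsilyl)oxy]-2-[(triethylsilyl)oxy]-2-{(2S)-2-[(triethylsilyl)oxy]but-3-en-1-yl}nonadec-12-enal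
Product: 24 (3RS,4R,6S,14Z)-6-[(tert-butyldimethylsilyl)oxy]-4-[(triethylsilyl)oxy]-4-{(2S)-2-[(triethylsilyl)oxy]but-3-en-1-yl}henicosa-1,14-dien-3-ol
Conditions: CH2=CHMgBr, THF, −78 → −20 °C
Reagents that add atoms: vinylmagnesium bromide, C=C[Mg]Br
Why: Grignard 1,2-addition forms C1–C2; the new C1 carbinol is formed as a mixture, which does not matter because C1 is oxidised in step 19, and the cold quench limits silyl migration from the C6 oxygen to the C1 alkoxide.

Step 18
Reactants: 24 (3RS,4R,6S,14Z)-6-[(tert-butyldimethylsilyl)oxy]-4-[(triethylsilyl)oxy]-4-{(2S)-2-[(triethylsilyl)oxy]but-3-en-1-yl}henicosa-1,14-dien-3-ol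
Product: 25 (1RS,4S,6R)-6-{(2S,10Z)-2-[(tert-butyldimethylsilyl)oxy]heptadec-10-en-1-yl}-4,6-bis[(triethylsilyl)oxy]cyclohex-2-en-1-ol
Conditions: second-generation Grubbs catalyst RuCl2(=CHPh)(PCy3)(H2IMes) (5 mol%), CH2Cl2 (5 mM), 40 °C
Reagents that add atoms: none
Why: Ring-closing metathesis of the two terminal vinyl groups forms C2=C3 in a six-membered ring with loss of ethene; terminal alkenes engage the ruthenium carbene far faster than the internal C10′=C11′ alkene, and high dilution with a short reaction time should keep that alkene out of the reaction.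

Step 19
Reactants: 25 (1RS,4S,6R)-6-{(2S,10Z)-2-[(tert-butyldimethylsilyl)oxy]heptadec-10-en-1-yl}-4,6-bis[(triethylsilyl)oxy]cyclohex-2-en-1-ol
Product: 26 (4S,6R)-6-{(2S,10Z)-2-[(tert-butyldimethylsilyl)oxy]heptadec-10-en-1-yl}-4,6-bis[(triethylsilyl)oxy]cyclohex-2-en-1-one
Conditions: Dess–Martin periodinane, NaHCO3, CH2Cl2, 0 °C → rt
Reagents that add atoms: none
Why: Oxidation of the only free (allylic) hydroxyl gives the enone, and both C1 epimers converge on one compound.

Step 20
Reactants: 26 (4S,6R)-6-{(2S,10Z)-2-[(tert-butyldimethylsilyl)oxy]heptadec-10-en-1-yl}-4,6-bis[(triethylsilyl)oxy]cyclohex-2-en-1-one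
Product: 27 (4S,6R)-4,6-dihydroxy-6-[(2S,10Z)-2-hydroxyheptadec-10-en-1-yl]cyclohex-2-en-1-one
Conditions: HF·pyridine, pyridine, THF, 0 °C → rt
Reagents that add atoms: none
Why: Fluoride-mediated desilylation with pyridine-buffered HF removes all three silyl groups without base, so the 4-hydroxy enone and the α-ketol should neither eliminate nor rearrange.

## Compound list

1 | (9Z)-hexadec-9-en-1-ol (palmitoleyl alcohol) | CCCCCC/C=C\CCCCCCCCO | starting material
2 | (9Z)-hexadec-9-enal | CCCCCC/C=C\CCCCCCCC=O | intermediate
3 | rac-2-[(8Z)-pentadec-8-en-1-yl]oxirane | CCCCCC/C=C\CCCCCCCC1CO1 | intermediate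
4 | (2S)-2-[(8Z)-pentadec-8-en-1-yl]oxirane | CCCCCC/C=C\CCCCCCC[C@H]1CO1 | intermediate
5 | prop-2-yn-1-ol (propargyl alcohol) | OCC#C | starting material
6 | 1-methoxy-4-[(prop-2-yn-1-yloxy)methyl]benzene | C#CCOCc1ccc(OC)cc1 | intermediate
7 | prop-2-enal (acrolein) | C=CC=O | starting material
8 | {3-[(4-methoxybenzyl)oxy]prop-1-yn-1-yl}lithium | [Li]C#CCOCc1ccc(OC)cc1 | intermediate
9 | lithium rac-6-[(4-methoxybenzyl)oxy]hex-1-en-4-yn-3-olate | C=CC(O[Li])C#CCOCc1ccc(OC)cc1 | intermediate
10 | rac-6-[(4-methoxybenzyl)oxy]hex-1-en-4-yn-3-yl acetate | C=CC(OC(C)=O)C#CCOCc1ccc(OC)cc1 | intermediate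
11 | (3R)-6-[(4-methoxybenzyl)oxy]hex-1-en-4-yn-3-ol | C=C[C@@H](O)C#CCOCc1ccc(OC)cc1 | intermediate
12 | sodium cyclic alkenyl(alkoxy)aluminate: five-membered ring O–Al–C6=C5–C4, aluminium also carrying two 2-methoxyethoxide ligands | [Na+].C=C[C@@H]1C=C(COCc2ccc(OC)cc2)[Al-](OCCOC)(OCCOC)O1 | intermediate
13 | (3R,4Z)-5-iodo-6-[(4-methoxybenzyl)oxy]hexa-1,4-dien-3-ol | C=C[C@@H](O)/C=C(/COCc1ccc(OC)cc1)I | intermediate
14 | (3R,4Z)-5-iodo-6-[(4-methoxybenzyl)oxy]-3-[(triethylsilyl)oxy]hexa-1,4-diene | C=C[C@@H](O[Si](CC)(CC)CC)/C=C(/COCc1ccc(OC)cc1)I | intermediate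
15 | alkenyllithium from 14 (lithium at C6, cis to C4) | C=C[C@@H](O[Si](CC)(CC)CC)/C=C(/COCc1ccc(OC)cc1)[Li] | intermediate
16 | (3R,4E,7S,15Z)-5-{[(4-methoxybenzyl)oxy]methyl}-3-[(triethylsilyl)oxy]docosa-1,4,15-trien-7-ol | C=C[C@@H](O[Si](CC)(CC)CC)/C=C(/COCc1ccc(OC)cc1)C[C@@H](O)CCCCCCC/C=C\CCCCCC | intermediate
17 | (3R,4E,7S,15Z)-7-[(tert-butyldimethylsilyl)oxy]-5-{[(4-methoxybenzyl)oxy]methyl}-3-[(triethylsilyl)oxy]docosa-1,4,15-triene | C=C[C@@H](O[Si](CC)(CC)CC)/C=C(/COCc1ccc(OC)cc1)C[C@@H](O[Si](C)(C)C(C)(C)C)CCCCCCC/C=C\CCCCCC | intermediate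
18 | (3R,4E,7S,15Z)-7-[(tert-butyldimethylsilyl)oxy]-5-{[(4-methoxybenzyl)oxy]methyl}docosa-1,4,15-trien-3-ol | C=C[C@@H](O)/C=C(/COCc1ccc(OC)cc1)C[C@@H](O[Si](C)(C)C(C)(C)C)CCCCCCC/C=C\CCCCCC | intermediate
19 | (1R)-1-[(2S,3S)-3-{(2S,10Z)-2-[(tert-butyldimethylsilyl)oxy]heptadec-10-en-1-yl}-3-{[(4-methoxybenzyl)oxy]methyl}oxiran-2-yl]prop-2-en-1-ol | C=C[C@@H](O)[C@@H]1O[C@]1(COCc1ccc(OC)cc1)C[C@@H](O[Si](C)(C)C(C)(C)C)CCCCCCC/C=C\CCCCCC | intermediate
20 | (3S,5S,7S,15Z)-7-[(tert-butyldimethylsilyl)oxy]-5-{[(4-methoxybenzyl)oxy]methyl}docosa-1,15-diene-3,5-diol | C=C[C@@H](O)C[C@@](O)(COCc1ccc(OC)cc1)C[C@@H](O[Si](C)(C)C(C)(C)C)CCCCCCC/C=C\CCCCCC | intermediate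
21 | (3S,5R,7S,15Z)-7-[(tert-butyldimethylsilyl)oxy]-5-{[(4-methoxybenzyl)oxy]methyl}-3,5-bis[(triethylsilyl)oxy]docosa-1,15-diene | C=C[C@@H](O[Si](CC)(CC)CC)C[C@@](O[Si](CC)(CC)CC)(COCc1ccc(OC)cc1)C[C@@H](O[Si](C)(C)C(C)(C)C)CCCCCCC/C=C\CCCCCC | intermediate
22 | (2R,4S,12Z)-4-[(tert-butyldimethylsilyl)oxy]-2-[(triethylsilyl)oxy]-2-{(2S)-2-[(triethylsilyl)oxy]but-3-en-1-yl}nonadec-12-en-1-ol | C=C[C@@H](O[Si](CC)(CC)CC)C[C@@](O[Si](CC)(CC)CC)(CO)C[C@@H](O[Si](C)(C)C(C)(C)C)CCCCCCC/C=C\CCCCCC | intermediate
23 | (2R,4S,12Z)-4-[(tert-butyldimethylsilyl)oxy]-2-[(triethylsilyl)oxy]-2-{(2S)-2-[(triethylsilyl)oxy]but-3-en-1-yl}nonadec-12-enal | C=C[C@@H](O[Si](CC)(CC)CC)C[C@@](O[Si](CC)(CC)CC)(C=O)C[C@@H](O[Si](C)(C)C(C)(C)C)CCCCCCC/C=C\CCCCCC | intermediate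
24 | (3RS,4R,6S,14Z)-6-[(tert-butyldimethylsilyl)oxy]-4-[(triethylsilyl)oxy]-4-{(2S)-2-[(triethylsilyl)oxy]but-3-en-1-yl}henicosa-1,14-dien-3-ol | C=C[C@@H](O[Si](CC)(CC)CC)C[C@@](O[Si](CC)(CC)CC)(C(O)C=C)C[C@@H](O[Si](C)(C)C(C)(C)C)CCCCCCC/C=C\CCCCCC | intermediate
25 | (1RS,4S,6R)-6-{(2S,10Z)-2-[(tert-butyldimethylsilyl)oxy]heptadec-10-en-1-yl}-4,6-bis[(triethylsilyl)oxy]cyclohex-2-en-1-ol | CCCCCC/C=C\CCCCCCC[C@H](O[Si](C)(C)C(C)(C)C)C[C@@]1(O[Si](CC)(CC)CC)C[C@H](O[Si](CC)(CC)CC)C=CC1O | intermediate
26 | (4S,6R)-6-{(2S,10Z)-2-[(tert-butyldimethylsilyl)oxy]heptadec-10-en-1-yl}-4,6-bis[(triethylsilyl)oxy]cyclohex-2-en-1-one | CCCCCC/C=C\CCCCCCC[C@H](O[Si](C)(C)C(C)(C)C)C[C@@]1(O[Si](CC)(CC)CC)C[C@H](O[Si](CC)(CC)CC)C=CC1=O | intermediate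
27 | (4S,6R)-4,6-dihydroxy-6-[(2S,10Z)-2-hydroxyheptadec-10-en-1-yl]cyclohex-2-en-1-one | CCCCCC/C=C\CCCCCCC[C@H](O)C[C@@]1(O)C[C@H](O)C=CC1=O | target

## Step count and least certain steps

Total: 20 steps. Longest linear sequence: 17 steps (steps 4–20, from 5); the epoxide branch (steps 1–3) joins at step 9.

Step 12 (key step). What may go wrong: poor facial selectivity, because the vanadium transition state prefers a small O–C4–C5=C6 angle that works against the allylic-strain rotamer, and competing oxidation of the bis-allylic carbinol to the cross-conjugated dienone. Fallback with reagent control instead of substrate control, setting out from 17 and returning at 23: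
- The PMB ether of 17 is cleaved with DDQ in wet CH2Cl2 to the C1 allylic alcohol F1, a primary E-allylic alcohol.
- Sharpless asymmetric epoxidation of F1 (Ti(OiPr)4, L-(+)-diisopropyl tartrate, t-BuOOH, 4 Å sieves, CH2Cl2, −20 °C) should deliver oxygen to the same alkene face and give epoxy alcohol F2.
- LiAlH4 in THF opens F2 at the secondary C5, since C6 is fully substituted, to give 1,2-diol F3.
- Oxidation of the primary hydroxyl (SO3·pyridine, DMSO, i-Pr2NEt) gives hydroxy aldehyde F4.
- Et3SiOTf/2,6-lutidine caps C6–OH and gives 23.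

Step 9. What may go wrong: loss of the alkenyllithium before it meets the epoxide, by migration of the triethylsilyl group from the C4 oxygen to C6 or by expulsion of the C1 alkoxide, and Lewis-acid rearrangement of the epoxide. Fallback by palladium-catalysed coupling of an organozinc reagent, setting out from 4 and 14 and returning at 17:
- 4 is opened with LiI/AcOH in THF to iodohydrin F5.
- F5 is silylated (t-BuMe2SiCl, imidazole) to silyl ether F6.
- Activated zinc dust in DMA inserts to give alkylzinc iodide F7, a β-silyloxy organozinc that does not eliminate readily.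
- Negishi coupling of F7 with 14 (Pd(PPh3)4, THF/DMA, rt) should give 17 directly with retention of the alkene geometry. This also makes step 10 unnecessary.

Step 18. What may go wrong: isomerisation of the free C1 allylic alcohol to a ketone by ruthenium hydride formed on catalyst decay, slow closure of one C1 epimer, and, on longer exposure, secondary metathesis or Z-to-E isomerisation at C10′=C11′. Fallback with a different substrate class for the ring closure, setting out from 24 and returning at 26: 24 is oxidised first (Dess–Martin periodinane, NaHCO3) to vinyl ketone F8, in which both C1 epimers have converged and no allylic alcohol remains, and F8 is closed by enone ring-closing metathesis with the same catalyst to give 26, so step 19 is not needed.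

Step 6. What may go wrong: insufficient enantiodiscrimination, because both carbinol substituents are slim unsaturated groups, or a reversed preference; in the latter case the (R)-acetate would simply remain and could be cleaved with K2CO3/MeOH. Fallback by asymmetric C–C bond formation instead of resolution, setting out from 6 and 7 and returning at 11: catalytic enantioselective alkynylation of 7 with 6 using a dinuclear zinc catalyst made from Zn(CH3)2 and a ProPhenol ligand, with the ligand enantiomer chosen for the (R)-carbinol, gives 11 directly without a new intermediate (F0).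

## Further compounds

F1 | step 12 | (3R,4E,7S,15Z)-7-[(tert-butyldimethylsilyl)oxy]-5-(hydroxymethyl)-3-[(triethylsilyl)oxy]docosa-1,4,15-triene (C1 allylic alcohol) | C=C[C@@H](O[Si](CC)(CC)CC)/C=C(/CO)C[C@@H](O[Si](C)(C)C(C)(C)C)CCCCCCC/C=C\CCCCCC
F2 | step 12 | {(2S,3S)-2-{(2S,10Z)-2-[(tert-butyldimethylsilyl)oxy]heptadec-10-en-1-yl}-3-{(1R)-1-[(triethylsilyl)oxy]prop-2-en-1-yl}oxiran-2-yl}methanol | C=C[C@@H](O[Si](CC)(CC)CC)[C@@H]1O[C@]1(CO)C[C@@H](O[Si](C)(C)C(C)(C)C)CCCCCCC/C=C\CCCCCC
F3 | step 12 | (2R,4S,12Z)-4-[(tert-butyldimethylsilyl)oxy]-2-{(2S)-2-[(triethylsilyl)oxy]but-3-en-1-yl}nonadec-12-ene-1,2-diol | C=C[C@@H](O[Si](CC)(CC)CC)C[C@@](O)(CO)C[C@@H](O[Si](C)(C)C(C)(C)C)CCCCCCC/C=C\CCCCCC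
F4 | step 12 | (2R,4S,12Z)-4-[(tert-butyldimethylsilyl)oxy]-2-hydroxy-2-{(2S)-2-[(triethylsilyl)oxy]but-3-en-1-yl}nonadec-12-enal | C=C[C@@H](O[Si](CC)(CC)CC)C[C@@](O)(C=O)C[C@@H](O[Si](C)(C)C(C)(C)C)CCCCCCC/C=C\CCCCCC
F5 | step 9 | (2S,10Z)-1-iodoheptadec-10-en-2-ol | CCCCCC/C=C\CCCCCCC[C@H](O)CI
F6 | step 9 | tert-butyl{[(2S,10Z)-1-iodoheptadec-10-en-2-yl]oxy}dimethylsilane | CCCCCC/C=C\CCCCCCC[C@H](O[Si](C)(C)C(C)(C)C)CI
F7 | step 9 | {(2S,10Z)-2-[(tert-butyldimethylsilyl)oxy]heptadec-10-en-1-yl}zinc iodide | CCCCCC/C=C\CCCCCCC[C@H](O[Si](C)(C)C(C)(C)C)C[Zn]I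
F8 | step 18 | (4R,6S,14Z)-6-[(tert-butyldimethylsilyl)oxy]-4-[(triethylsilyl)oxy]-4-{(2S)-2-[(triethylsilyl)oxy]but-3-en-1-yl}henicosa-1,14-dien-3-one | C=C[C@@H](O[Si](CC)(CC)CC)C[C@@](O[Si](CC)(CC)CC)(C(=O)C=C)C[C@@H](O[Si](C)(C)C(C)(C)C)CCCCCCC/C=C\CCCCCC
F0 | step 6 | none | none
A1 | alternative 1 | (4S,6R)-4-[(tert-butyldimethylsilyl)oxy]-6-[(2S,10Z)-2-hydroxyheptadec-10-en-1-yl]-6-[(triethylsilyl)oxy]cyclohex-2-en-1-one | CCCCCC/C=C\CCCCCCC[C@H](O)C[C@@]1(O[Si](CC)(CC)CC)C[C@H](O[Si](C)(C)C(C)(C)C)C=CC1=O
A2 | alternative 1 | (3R,5S)-3-{(2S,3Z)-2-[(tert-butyldimethylsilyl)oxy]-4-iodobut-3-en-1-yl}-5-[(8Z)-pentadec-8-en-1-yl]-3-[(triethylsilyl)oxy]oxolan-2-one | CCCCCC/C=C\CCCCCCC[C@H]1C[C@@](O[Si](CC)(CC)CC)(C[C@H](O[Si](C)(C)C(C)(C)C)/C=C\I)C(=O)O1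
A3 | alternative 2 | 3-{(2S,10Z)-2-[(tert-butyldimethylsilyl)oxy]heptadec-10-en-1-yl}-7-oxabicyclo[4.1.0]heptane-3,4-diol with both hydroxyls and the oxirane on one face (syn 3,4-epoxy-1,6-diol in target locants) | CCCCCC/C=C\CCCCCCC[C@H](O[Si](C)(C)C(C)(C)C)C[C@@]1(O)C[C@@H]2O[C@@H]2C[C@@H]1O
A4 | alternative 2 | 1-{(2S,10Z)-2-[(tert-butyldimethylsilyl)oxy]heptadec-10-en-1-yl}cyclohex-4-ene-1,2-diol, hydroxyls cis, carbinols configured as C6 and C1 of A3 | CCCCCC/C=C\CCCCCCC[C@H](O[Si](C)(C)C(C)(C)C)C[C@@]1(O)CC=CC[C@@H]1O
A5 | alternative 2 | tert-butyldimethyl{[(2S,10Z)-1-phenylheptadec-10-en-2-yl]oxy}silane | CCCCCC/C=C\CCCCCCC[C@H](O[Si](C)(C)C(C)(C)C)Cc1ccccc1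
A6 | alternative 3 | (2R,4R)-4-[(tert-butyldimethylsilyl)oxy]-2-{(2S,10Z)-2-[(tert-butyldimethylsilyl)oxy]heptadec-10-en-1-yl}-2-hydroxycyclohexan-1-one | CCCCCC/C=C\CCCCCCC[C@H](O[Si](C)(C)C(C)(C)C)C[C@@]1(O)C[C@H](O[Si](C)(C)C(C)(C)C)CCC1=O
A7 | alternative 3 | (4R,8S,16Z)-4,8-bis[(tert-butyldimethylsilyl)oxy]-6-oxotricos-16-enal | CCCCCC/C=C\CCCCCCC[C@H](O[Si](C)(C)C(C)(C)C)CC(=O)C[C@H](O[Si](C)(C)C(C)(C)C)CCC=O
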